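Labdane numbering is used (C4 gem-dimethyl carbon, C5 and C10 ring-fusion carbons, C8 methylidene carbon, C9 side-chain carbon). The route rests on opening ring B at C6–C7 and C5–C10, which turns the trans-decalin into an acyclic trienal. An enantioselective intramolecular Diels–Alder reaction of diene C7=C8–C9=C10 with the (E)-enal C5=C6 closes rings A and B at once and sets the trans C5/C10 fusion with its angular methyl. It exploits three features: C6 is an unsubstituted methylene that can carry a traceless formyl activator, C1–C4 serve as tether, and the C8 methylidene with the C9 stereocentre is latent in a ring B allylsilane.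

Key step: step 8

Assumption: the (S)-configured oxazaborolidinium catalyst is taken to expose the Re face of the enal β-carbon C5 (formyl C–H···O binding model), which leads to (5R,10R); if the sense proves opposite, the (R)-catalyst is used with no other change.

Step 1
Reactants: 1 2,2-dimethylpent-4-enal
Product: 2 (2E)-4,4-dimethylhepta-2,6-dienal
Conditions: Ph3P=CHCHO (1.1 equiv), toluene, 90 °C
Reagents that add atoms: (triphenylphosphoranylidene)acetaldehyde, O=CC=P(c1ccccc1)(c1ccccc1)c1ccccc1
Why: Wittig olefination with a formyl-stabilised ylide should give the (E)-enal from the non-enolisable neopentyl aldehyde, and the conjugated product reacts more slowly with the ylide, so over-homologation is limited by stoichiometry.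

Step 2
Reactants: 2 (2E)-4,4-dimethylhepta-2,6-dienal
Product: 3 (5E)-7,7-dimethoxy-4,4-dimethylhepta-1,5-diene
Conditions: HC(OMe)3, MeOH, pyridinium p-toluenesulfonate (cat.), 25 °C
Reagents that add atoms: trimethyl orthoformate, COC(OC)OC; methanol, CO
Why: acid-catalysed acetalisation driven by the orthoformate masks the enal for the borane and organocerium steps, and conjugate addition of methanol is blocked by the quaternary carbon next to the β-position.

Step 3
Reactants: 4 methyl acetoacetate; 5 (4-bromobut-1-yn-1-yl)trimethylsilane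
Product: 6 methyl 2-acetyl-6-(trimethylsilyl)hex-5-ynoate (racemic)
Conditions: NaH, THF/DMF, 0 °C; then 5, NaI (cat.), 60 °C
Reagents that add atoms: none
Why: acetoacetic ester C-alkylation (SN2 of the soft enolate on the primary halide with iodide catalysis) installs C11–C14 as a masked butynyl chain, and the racemic stereocentre is erased in step 4.

Step 4
Reactants: 6 methyl 2-acetyl-6-(trimethylsilyl)hex-5-ynoate
Product: 7 methyl (2E)-3-{[(trifluoromethyl)sulfonyl]oxy}-2-[4-(trimethylsilyl)but-3-yn-1-yl]but-2-enoate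
Conditions: Tf2O, aq. Me4NOH, hexanes, 5 °C
Reagents that add atoms: trifluoromethanesulfonic anhydride, O=S(=O)(OS(=O)(=O)C(F)(F)F)C(F)(F)F
Why: stereoselective enol triflate formation from a β-keto ester, in which the non-chelating tetramethylammonium enolate reacts through its dipole-minimised form (enolate oxygen anti to the ester carbonyl), so the triflate should end up trans to the ester, whereas a chelating lithium enolate would give the (Z) isomer.

Step 5
Reactants: 3 (5E)-7,7-dimethoxy-4,4-dimethylhepta-1,5-diene; 7 methyl (2E)-3-{[(trifluoromethyl)sulfonyl]oxy}-2-[4-(trimethylsilyl)but-3-yn-1-yl]but-2-enoate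
Product: 9 methyl (2E,8E)-10,10-dimethoxy-3,7,7-trimethyl-2-[4-(trimethylsilyl)but-3-yn-1-yl]deca-2,8-dienoate, via alkyl-9-borabicyclononane 8 (not isolated)
Conditions: 3, 9-BBN-H, THF, 0 → 25 °C; then 7, PdCl2(dppf) (5 mol%, dppf = 1,1'-bis(diphenylphosphino)ferrocene), AsPh3, aq. K3PO4, DMF, 25 °C
Reagents that add atoms: none
Why: 9-BBN hydroborates only the monosubstituted alkene of 3 (anti-Markovnikov), and the B-alkyl Suzuki–Miyaura coupling of the vinylogous acyl triflate proceeds with retention, which fixes the C1 tether trans to the ester at the tetrasubstituted C9=C10 alkene.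

Step 6
Reactants: 9 methyl (2E,8E)-10,10-dimethoxy-3,7,7-trimethyl-2-[4-(trimethylsilyl)but-3-yn-1-yl]deca-2,8-dienoate
Product: 11 trimethyl{(3E,9E)-11,11-dimethoxy-4,8,8-trimethyl-2-methylidene-3-[4-(trimethylsilyl)but-3-yn-1-yl]undeca-3,9-dien-1-yl}silane, via bis(silylmethyl) carbinol 10 (not isolated)
Conditions: Me3SiCH2MgCl (4 equiv), anhydrous CeCl3, THF, −78 → 25 °C; aq. NH4Cl; then SiO2, CH2Cl2, 25 °C
Reagents that add atoms: (trimethylsilyl)methylmagnesium chloride, C[Si](C)(C)C[Mg]Cl
Why: double 1,2-addition of the weakly basic organocerium reagent to the ester followed by Peterson elimination of one β-silyl arm of the tertiary carbinol converts the ester carbon into C8 of a 2-(silylmethyl)-1,3-diene, with cerium suppressing γ-deprotonation and no stereocentre being formed.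

Step 7
Reactants: 11 trimethyl{(3E,9E)-11,11-dimethoxy-4,8,8-trimethyl-2-methylidene-3-[4-(trimethylsilyl)but-3-yn-1-yl]undeca-3,9-dien-1-yl}silane
Product: 12 (2E,8E)-4,4,8-trimethyl-10-methylidene-11-(trimethylsilyl)-9-[4-(trimethylsilyl)but-3-yn-1-yl]undeca-2,8-dienal
Conditions: pyridinium p-toluenesulfonate (cat.), acetone/H2O, 25 °C; used at once
Reagents that add atoms: water, O
Why: hydrolysis of the allylic acetal through its conjugated oxocarbenium ion is far faster than protodesilylation of the allylsilane at this weak acidity, so the trienal should be released without touching the diene.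

Step 8
Reactants: 12 (2E,8E)-4,4,8-trimethyl-10-methylidene-11-(trimethylsilyl)-9-[4-(trimethylsilyl)but-3-yn-1-yl]undeca-2,8-dienal
Product: 13 (1R,4aR,8aR)-4a,8,8-trimethyl-4-[4-(trimethylsilyl)but-3-yn-1-yl]-3-[(trimethylsilyl)methyl]-1,2,4a,5,6,7,8,8a-octahydronaphthalene-1-carbaldehyde
Conditions: (3aS)-1-(2-methylphenyl)-3,3-diphenyltetrahydro-1H,3H-pyrrolo[1,2-c][1,3,2]oxazaborole (20 mol%), (CF3SO2)2NH (17 mol%), CH2Cl2 (0.02 M), −78 → −20 °C
Reagents that add atoms: none
Why: Coordination of the formyl oxygen to the cationic oxazaborolidinium lowers the LUMO of the (E)-enal, and the tethered diene C7=C8–C9=C10 adds across C5=C6 in a concerted, asynchronous intramolecular [4+2] cycloaddition (type 1 intramolecular Diels–Alder reaction), the closest precedents being oxazaborolidinium-catalysed cyclisations of trienals and Lewis-acid-catalysed cycloadditions of 2-(silylmethyl)butadienes with enals. Ring B closes as the new cyclohexene through the C6–C7 and C5–C10 bonds, and ring A closes in the fused mode because the tether C1–C4 spans C10 and C5. The trans ring fusion (C10 methyl anti to H5) should follow from the endo transition state, in which the formyl group lies under the diene and the tether is exo, combined with the (8E) diene geometry that places the tether outside and the methyl inside; C6 is set in the same event (formyl cis to H5, dictated by the (E)-enal) and is erased in step 9. The absolute sense (5R,10R) is set by the catalyst, whose phenyl group shields the Si face of C5 in the formyl C–H···O bound complex so that the diene adds to the Re face. The step needs endo over exo selectivity and catalyst-controlled facial selectivity; the regiochemistry is enforced by the four-atom tether, the slight deficit of acid keeps the diene from protodesilylation, and the nucleophilic allylsilane terminus C7 cannot reach the carbonyl or C5 through a ring of reasonable size.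

Step 9
Reactants: 13 (1R,4aR,8aR)-4a,8,8-trimethyl-4-[4-(trimethylsilyl)but-3-yn-1-yl]-3-[(trimethylsilyl)methyl]-1,2,4a,5,6,7,8,8a-octahydronaphthalene-1-carbaldehyde
Product: 14 trimethyl{4-[(4aR,8aR)-5,5,8a-trimethyl-2-[(trimethylsilyl)methyl]-3,4,4a,5,6,7,8,8a-octahydronaphthalen-1-yl]but-1-yn-1-yl}silane
Conditions: RhCl(PPh3)3 (1.1 equiv), toluene, 110 °C
Reagents that add atoms: none
Why: Tsuji–Wilkinson decarbonylation (oxidative addition of the formyl C–H bond, CO extrusion, C–H reductive elimination) removes the activating group and the C6 stereocentre, and the tetrasubstituted alkene is too hindered for competing hydroacylation.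

Step 10
Reactants: 14 trimethyl{4-[(4aR,8aR)-5,5,8a-trimethyl-2-[(trimethylsilyl)methyl]-3,4,4a,5,6,7,8,8a-octahydronaphthalen-1-yl]but-1-yn-1-yl}silane
Product: 16 (1R,4aR,8aR)-1-(but-3-yn-1-yl)-5,5,8a-trimethyl-2-methylidenedecahydronaphthalene, via silylalkyne 15 (not isolated)
Conditions: CF3CO2H (2 equiv), CH2Cl2, −20 → 0 °C; then K2CO3 (excess), MeOH, 25 °C
Reagents that add atoms: none
Why: SE2' protodesilylation in which the proton should add to C9 on the face opposite the axial C10 methyl (axial attack through a chair-like transition state) and the β-silyl cation at C8 collapses to the exocyclic methylene, giving H9 cis to H5 (9R), after which carbonate in methanol cleaves only the alkynyl C–Si bond.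

Step 11
Reactants: 16 (1R,4aR,8aR)-1-(but-3-yn-1-yl)-5,5,8a-trimethyl-2-methylidenedecahydronaphthalene
Product: 19 (2E)-3-methyl-5-[(1R,4aR,8aR)-5,5,8a-trimethyl-2-methylidenedecahydronaphthalen-1-yl]pent-2-en-1-ol (ent-copalol), via alkenylalane 17 (not isolated), via lithium alanate 18 (not isolated)
Conditions: Me3Al (2.5 equiv), Cp2ZrCl2 (0.25 equiv), CH2Cl2, 25 °C; then n-BuLi, THF, −78 °C; (CH2O)n, −78 → 25 °C; cold dilute aq. HCl work-up
Reagents that add atoms: trimethylaluminium, C[Al](C)C; formaldehyde (as paraformaldehyde), C=O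
Why: Negishi zirconium-catalysed carboalumination adds methyl and aluminium syn across the terminal alkyne (methyl to the internal carbon), and hydroxymethylation of the alanate with retention should give the (13E)-allylic alcohol, the 1,1-disubstituted ring alkene being far less reactive.

Step 12
Reactants: 19 (2E)-3-methyl-5-[(1R,4aR,8aR)-5,5,8a-trimethyl-2-methylidenedecahydronaphthalen-1-yl]pent-2-en-1-ol
Product: 20 3-{[(2E)-3-methyl-5-[(1R,4aR,8aR)-5,5,8a-trimethyl-2-methylidenedecahydronaphthalen-1-yl]pent-2-en-1-yl]oxy}-3-oxopropanoic acid (CNP0107438.1)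
Conditions: Meldrum's acid (1.1 equiv), toluene, 90 °C
Reagents that add atoms: Meldrum's acid (2,2-dimethyl-1,3-dioxane-4,6-dione), CC1(C)OC(=O)CC(=O)O1
Why: ring-opening acylation of the primary allylic alcohol by Meldrum's acid with loss of acetone should give the hydrogen malonate directly, below the temperature at which the half ester decarboxylates.

Compound list
1 | 2,2-dimethylpent-4-enal | C=CCC(C)(C)C=O | starting material
2 | (2E)-4,4-dimethylhepta-2,6-dienal | C=CCC(C)(C)/C=C/C=O | intermediate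
3 | (5E)-7,7-dimethoxy-4,4-dimethylhepta-1,5-diene | C=CCC(C)(C)/C=C/C(OC)OC | intermediate
4 | methyl acetoacetate | COC(=O)CC(C)=O | starting material
5 | (4-bromobut-1-yn-1-yl)trimethylsilane | C[Si](C)(C)C#CCCBr | starting material
6 | methyl 2-acetyl-6-(trimethylsilyl)hex-5-ynoate (racemic) | COC(=O)C(CCC#C[Si](C)(C)C)C(C)=O | intermediate
7 | methyl (2E)-3-{[(trifluoromethyl)sulfonyl]oxy}-2-[4-(trimethylsilyl)but-3-yn-1-yl]but-2-enoate | COC(=O)/C(CCC#C[Si](C)(C)C)=C(\C)OS(=O)(=O)C(F)(F)F | intermediate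
8 | 9-[(5E)-7,7-dimethoxy-4,4-dimethylhept-5-en-1-yl]-9-borabicyclo[3.3.1]nonane | COC(OC)/C=C/C(C)(C)CCCB1C2CCCC1CCC2 | intermediate
9 | methyl (2E,8E)-10,10-dimethoxy-3,7,7-trimethyl-2-[4-(trimethylsilyl)but-3-yn-1-yl]deca-2,8-dienoate | COC(=O)/C(CCC#C[Si](C)(C)C)=C(\C)CCCC(C)(C)/C=C/C(OC)OC | intermediate
10 | (3E,9E)-11,11-dimethoxy-4,8,8-trimethyl-1-(trimethylsilyl)-2-[(trimethylsilyl)methyl]-3-[4-(trimethylsilyl)but-3-yn-1-yl]undeca-3,9-dien-2-ol | C[Si](C)(C)CC(O)(C[Si](C)(C)C)/C(CCC#C[Si](C)(C)C)=C(\C)CCCC(C)(C)/C=C/C(OC)OC | intermediate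
11 | trimethyl{(3E,9E)-11,11-dimethoxy-4,8,8-trimethyl-2-methylidene-3-[4-(trimethylsilyl)but-3-yn-1-yl]undeca-3,9-dien-1-yl}silane | C[Si](C)(C)CC(=C)/C(CCC#C[Si](C)(C)C)=C(\C)CCCC(C)(C)/C=C/C(OC)OC | intermediate
12 | (2E,8E)-4,4,8-trimethyl-10-methylidene-11-(trimethylsilyl)-9-[4-(trimethylsilyl)but-3-yn-1-yl]undeca-2,8-dienal | O=C/C=C/C(C)(C)CCC/C(C)=C(\CCC#C[Si](C)(C)C)C(=C)C[Si](C)(C)C | intermediate
13 | (1R,4aR,8aR)-4a,8,8-trimethyl-4-[4-(trimethylsilyl)but-3-yn-1-yl]-3-[(trimethylsilyl)methyl]-1,2,4a,5,6,7,8,8a-octahydronaphthalene-1-carbaldehyde | C[Si](C)(C)CC=1C[C@@H](C=O)[C@@H]2C(C)(C)CCC[C@@]2(C)C=1CCC#C[Si](C)(C)C | intermediate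
14 | trimethyl{4-[(4aR,8aR)-5,5,8a-trimethyl-2-[(trimethylsilyl)methyl]-3,4,4a,5,6,7,8,8a-octahydronaphthalen-1-yl]but-1-yn-1-yl}silane | C[Si](C)(C)CC=1CC[C@@H]2C(C)(C)CCC[C@@]2(C)C=1CCC#C[Si](C)(C)C | intermediate
15 | trimethyl{4-[(1R,4aR,8aR)-5,5,8a-trimethyl-2-methylidenedecahydronaphthalen-1-yl]but-1-yn-1-yl}silane | C=C1CC[C@@H]2C(C)(C)CCC[C@@]2(C)[C@@H]1CCC#C[Si](C)(C)C | intermediate
16 | (1R,4aR,8aR)-1-(but-3-yn-1-yl)-5,5,8a-trimethyl-2-methylidenedecahydronaphthalene | C=C1CC[C@@H]2C(C)(C)CCC[C@@]2(C)[C@@H]1CCC#C | intermediate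
17 | dimethyl{(1E)-2-methyl-4-[(1R,4aR,8aR)-5,5,8a-trimethyl-2-methylidenedecahydronaphthalen-1-yl]but-1-en-1-yl}alumane | C=C1CC[C@@H]2C(C)(C)CCC[C@@]2(C)[C@@H]1CC/C(C)=C/[Al](C)C | intermediate
18 | lithium butyl(dimethyl){(1E)-2-methyl-4-[(1R,4aR,8aR)-5,5,8a-trimethyl-2-methylidenedecahydronaphthalen-1-yl]but-1-en-1-yl}alanate | C=C1CC[C@@H]2C(C)(C)CCC[C@@]2(C)[C@@H]1CC/C(C)=C/[Al-](C)(C)CCCC.[Li+] | intermediate
19 | (2E)-3-methyl-5-[(1R,4aR,8aR)-5,5,8a-trimethyl-2-methylidenedecahydronaphthalen-1-yl]pent-2-en-1-ol (ent-copalol) | C=C1CC[C@@H]2C(C)(C)CCC[C@@]2(C)[C@@H]1CC/C(C)=C/CO | intermediate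
20 | 3-{[(2E)-3-methyl-5-[(1R,4aR,8aR)-5,5,8a-trimethyl-2-methylidenedecahydronaphthalen-1-yl]pent-2-en-1-yl]oxy}-3-oxopropanoic acid | C=C1CC[C@@H]2C(C)(C)CCC[C@@]2(C)[C@@H]1CC/C(C)=C/COC(=O)CC(=O)O | target

Total step count: 12. Longest linear sequence: 10 steps (steps 3–12 from methyl acetoacetate; equally steps 1, 2 and 5–12 from 2,2-dimethylpent-4-enal).

Steps most likely to fail

Step 8. The tetrasubstituted diene with its inside methyl may cyclise too slowly at the temperature where the catalyst controls facial and endo selection, so that warming lets uncatalysed or exo cyclisation erode enantiomeric purity and the trans ring fusion. The fallback replaces catalyst control by auxiliary control and sets out from trienal 12. Pinnick oxidation (NaClO2, NaH2PO4, 2-methyl-2-butene) should give the trienoic acid F1. Mixed pivalic anhydride coupling with lithiated (R)-4-benzyloxazolidin-2-one should give the imide F2. Chelate-controlled endo cycloaddition with Me2AlCl in CH2Cl2 at −30 °C, in which the benzyl group blocks the Si face of the s-cis enoyl unit, should give the cycloadduct F3. LiBH4 then cleaves the auxiliary to the primary alcohol F4, and Dess–Martin oxidation brings the route back at aldehyde 13.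

Step 6. Double addition of the bulky organocerium reagent to the hindered, conjugated tetrasubstituted ester may stall before or after the first addition. The fallback builds the diene by cross-coupling and sets out from ester 9. Amidation with MeNH(OMe)·HCl and i-PrMgCl should give the Weinreb amide F5, and MeMgBr then gives the methyl ketone F6. Kinetic enolisation at the methyl group with KN(SiMe3)2 and trapping with PhNTf2 at −78 °C should give the dienyl triflate F7. Kumada coupling with Me3SiCH2MgCl and Pd(PPh3)4 returns to diene 11.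

Step 10. Protonation at C9 may show insufficient facial selectivity. The fallback moves C9 under thermodynamic control and sets out from 14. Only the acid stage is run (CF3CO2H, CH2Cl2, aqueous NaHCO3 work-up), and the product is taken on as the C9-epimeric silylalkyne mixture F8. Ozonolysis of the exocyclic alkene (O3, CH2Cl2/MeOH, −78 °C; Me2S) should give the nor-ketone F9. NaOMe in MeOH equilibrates C9 to the equatorial side chain and removes the alkynyl silicon, giving the ketone F10. Wittig methylenation (Ph3P=CH2, THF) comes back at alkyne 16.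

Further compounds
F1 | step 8 | (2E,8E)-4,4,8-trimethyl-10-methylidene-11-(trimethylsilyl)-9-[4-(trimethylsilyl)but-3-yn-1-yl]undeca-2,8-dienoic acid | OC(=O)/C=C/C(C)(C)CCC/C(C)=C(\CCC#C[Si](C)(C)C)C(=C)C[Si](C)(C)C
F2 | step 8 | (4R)-4-benzyl-3-[(2E,8E)-4,4,8-trimethyl-10-methylidene-11-(trimethylsilyl)-9-[4-(trimethylsilyl)but-3-yn-1-yl]undeca-2,8-dienoyl]-1,3-oxazolidin-2-one | O=C(/C=C/C(C)(C)CCC/C(C)=C(\CCC#C[Si](C)(C)C)C(=C)C[Si](C)(C)C)N1C(=O)OC[C@H]1Cc2ccccc2
F3 | step 8 | (4R)-4-benzyl-3-{[(1R,4aR,8aR)-4a,8,8-trimethyl-4-[4-(trimethylsilyl)but-3-yn-1-yl]-3-[(trimethylsilyl)methyl]-1,2,4a,5,6,7,8,8a-octahydronaphthalen-1-yl]carbonyl}-1,3-oxazolidin-2-one | C[Si](C)(C)CC=1C[C@@H](C(=O)N3C(=O)OC[C@H]3Cc4ccccc4)[C@@H]2C(C)(C)CCC[C@@]2(C)C=1CCC#C[Si](C)(C)C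
F4 | step 8 | [(1R,4aR,8aR)-4a,8,8-trimethyl-4-[4-(trimethylsilyl)but-3-yn-1-yl]-3-[(trimethylsilyl)methyl]-1,2,4a,5,6,7,8,8a-octahydronaphthalen-1-yl]methanol | C[Si](C)(C)CC=1C[C@@H](CO)[C@@H]2C(C)(C)CCC[C@@]2(C)C=1CCC#C[Si](C)(C)C
F5 | step 6 | (2E,8E)-N,10,10-trimethoxy-N,3,7,7-tetramethyl-2-[4-(trimethylsilyl)but-3-yn-1-yl]deca-2,8-dienamide | CON(C)C(=O)/C(CCC#C[Si](C)(C)C)=C(\C)CCCC(C)(C)/C=C/C(OC)OC
F6 | step 6 | (3E,9E)-11,11-dimethoxy-4,8,8-trimethyl-3-[4-(trimethylsilyl)but-3-yn-1-yl]undeca-3,9-dien-2-one | CC(=O)/C(CCC#C[Si](C)(C)C)=C(\C)CCCC(C)(C)/C=C/C(OC)OC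
F7 | step 6 | (3E,9E)-11,11-dimethoxy-4,8,8-trimethyl-3-[4-(trimethylsilyl)but-3-yn-1-yl]undeca-1,3,9-trien-2-yl trifluoromethanesulfonate | C=C(OS(=O)(=O)C(F)(F)F)/C(CCC#C[Si](C)(C)C)=C(\C)CCCC(C)(C)/C=C/C(OC)OC
F8 | step 10 | trimethyl{4-[(4aR,8aR)-5,5,8a-trimethyl-2-methylidenedecahydronaphthalen-1-yl]but-1-yn-1-yl}silane (C1 epimer mixture) | C=C1CC[C@@H]2C(C)(C)CCC[C@@]2(C)C1CCC#C[Si](C)(C)C
F9 | step 10 | (4aR,8aR)-5,5,8a-trimethyl-1-[4-(trimethylsilyl)but-3-yn-1-yl]octahydronaphthalen-2(1H)-one (C1 epimer mixture) | O=C1CC[C@@H]2C(C)(C)CCC[C@@]2(C)C1CCC#C[Si](C)(C)C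
F10 | step 10 | (1S,4aR,8aR)-1-(but-3-yn-1-yl)-5,5,8a-trimethyloctahydronaphthalen-2(1H)-one | O=C1CC[C@@H]2C(C)(C)CCC[C@@]2(C)[C@@H]1CCC#C
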